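## Retrosynthetic overview

1. Target 21 ⇐ 14-alcohol 20: the last step is a chemoselective oxidation of the primary allylic C14–OH.
2. 20 ⇐ lactol 18: one chromium(II) step closes the ten-membered carbocycle at C6–C7 (the farnesyl C1–C10 bond of germacrene formation) and then the γ-lactone (O6–C12). It runs on an unprotected lactol as latent (Z)-enal and sets C6 and C7 under control of C8.
3. 18 ⇐ enal 13 + diene 16: an asymmetric hetero-Diels–Alder reaction builds a temporary dihydropyran that sets C2, fixes the 4,5-cis olefin, brings C15–OAc and masks C6=O together with C2–OH.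
4. 13 ⇐ aldehyde 9 (Morita–Baylis–Hillman, SN2′ bromination) ⇐ alkylidene lactone 4 (Pd cyclocarbonylation sets the 1(10) geometry) ⇐ alkyne 1 + (R)-trityl glycidyl ether 2 (C8 from the chiral pool).
5. Ring order: temporary butyrolactone (4), temporary dihydropyran (17), then carbocycle and α-methylene lactone in one operation (20).

Assumption: locants use germacrane numbering (C1–C15, lactone C12/O6); centres that are destroyed later (carbinol C7 of 11, acetal carbon of 17, anomeric carbon of 18) are carried as mixtures or as the expected isomer.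

## Route

Step 1
Reactants: 1 3,3-diethoxyprop-1-yne; 2 (R)-trityl glycidyl ether, (2R)-2-[(triphenylmethoxy)methyl]oxirane
Product: 3 (2R)-6,6-diethoxy-1-(triphenylmethoxy)hex-4-yn-2-ol
Conditions: n-BuLi, THF, −78 °C; BF3·OEt2; then 2, −78 °C
Reagents that add atoms: none
Why: Yamaguchi–Hirao alkynylation; the alkynyl borate opens the epoxide only at the terminal CH2 (C9), so C8 is taken unchanged from the chiral pool.

Step 2
Reactants: 3
Product: 4 (3E,5R)-3-(2,2-diethoxyethylidene)-5-[(triphenylmethoxy)methyl]oxolan-2-one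
Conditions: Pd(dba)2 (4 mol %), dppb (4 mol %), CO (40 bar)/H2 (14 bar), CH2Cl2, 95 °C
Reagents that add atoms: carbon monoxide, [C-]#[O+]
Why: Pd-catalysed cyclocarbonylation of a homopropargylic alcohol (Norton/Alper type); H and the O8-tethered acyl carbon add syn across the alkyne (5-exo), which puts C14 on C10 and gives only the E-alkylidene lactone, i.e. C2 cis to C9 as in the target 1(10) olefin.

Step 3
Reactants: 4
Product: 5 (2R,4E)-6,6-diethoxy-4-(hydroxymethyl)-1-(triphenylmethoxy)hex-4-en-2-ol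
Conditions: DIBAL-H (3.5 equiv), CH2Cl2, −78 → 0 °C; Rochelle salt
Reagents that add atoms: none
Why: 1,2-hydride reduction of the conjugated lactone to the allylic diol; acetal, trityl ether and olefin geometry are untouched.

Step 4
Reactants: 5
Product: 7 (2R,4E)-6,6-diethoxy-4-{[(triisopropylsilyl)oxy]methyl}-1-(triphenylmethoxy)hex-4-en-2-yl 3-methylbutanoate, via primary TIPS ether 6 (not isolated)
Conditions: TIPSCl (1.05 equiv), imidazole, CH2Cl2, 0 °C; then isovaleric anhydride, Et3N, DMAP (cat.), rt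
Reagents that add atoms: chlorotriisopropylsilane, CC(C)[Si](Cl)(C(C)C)C(C)C; isovaleric anhydride, CC(C)CC(=O)OC(=O)CC(C)C
Why: the bulky silyl chloride takes only the primary allylic OH (C14), and the remaining C8–OH is then esterified by DMAP acyl transfer with no change at C8.

Step 5
Reactants: 7
Product: 8 (2R,4E)-6,6-diethoxy-1-hydroxy-4-{[(triisopropylsilyl)oxy]methyl}hex-4-en-2-yl 3-methylbutanoate
Conditions: CSA (10 mol %), EtOH/CH2Cl2 (1:1), 0 °C → rt, short time
Reagents that add atoms: none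
Why: acid-catalysed SN1 solvolysis of the trityl ether; in ethanol the diethyl acetal only exchanges with itself and the primary TIPS ether is stable, so only C7–OH is freed.

Step 6
Reactants: 8
Product: 9 (2R,4E)-6,6-diethoxy-1-oxo-4-{[(triisopropylsilyl)oxy]methyl}hex-4-en-2-yl 3-methylbutanoate
Conditions: Dess–Martin periodinane, CH2Cl2, 0 °C → rt; used at once
Reagents that add atoms: none
Why: Dess–Martin oxidation under neutral conditions; immediate use keeps the α-acyloxy aldehyde from epimerising at C8 and leaves no time for 1,2-acyl shift in 8.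

Step 7
Reactants: 9; 10 methyl acrylate
Product: 11 methyl (4R,6E)-8,8-diethoxy-3-hydroxy-2-methylidene-4-(3-methylbutanoyloxy)-6-{[(triisopropylsilyl)oxy]methyl}oct-6-enoate (both C3 epimers)
Conditions: 10 (15 equiv, neat), 3-hydroxyquinuclidine (25 mol %), MeOH (0.5 equiv), rt, stopped at full conversion
Reagents that add atoms: none
Why: Morita–Baylis–Hillman reaction; the α-acyloxy aldehyde is a fast acceptor, so contact with the amine is short, and the new carbinol centre (C7) is removed in step 8.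

Step 8
Reactants: 11
Product: 13 methyl (2Z,4R,6E)-2-(bromomethyl)-4-(3-methylbutanoyloxy)-8-oxo-6-{[(triisopropylsilyl)oxy]methyl}octa-2,6-dienoate, via bromo acetal 12 (not isolated)
Conditions: NBS, Me2S, CH2Cl2, −20 → 0 °C; then 5 % aq. oxalic acid, THF, rt
Reagents that add atoms: N-bromosuccinimide, O=C1CCC(=O)N1Br; water, O
Why: Corey–Kim-type SN2′ bromination of the Baylis–Hillman alcohol gives the conjugated (Z)-2-(bromomethyl)enoate (C8 cis to CH2Br), and the labile conjugated acetal is hydrolysed in the acidic work-up, so the base-sensitive δ-acyloxy enal appears only after all basic steps.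

Step 9
Reactants: 14 prop-2-yn-1-yl acetate; 15 ethyl vinyl ether
Product: 16 (3E)-4-ethoxy-2-methylidenebut-3-en-1-yl acetate
Conditions: Grubbs II (5 mol %), 15 (9 equiv), toluene, 80 °C, sealed tube
Reagents that add atoms: none
Why: cross enyne (enol ether–alkyne) metathesis gives the 1-ethoxy-3-substituted diene with all atoms retained; it forms as an E/Z mixture, of which the E isomer is the reactive diene in step 10.

Step 10
Reactants: 13; 16
Product: 17 methyl (2Z,4R,6E)-7-[(2S,6R)-4-(acetoxymethyl)-6-ethoxy-3,6-dihydro-2H-pyran-2-yl]-2-(bromomethyl)-4-(3-methylbutanoyloxy)-6-{[(triisopropylsilyl)oxy]methyl}hepta-2,6-dienoate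
Conditions: Jacobsen tridentate Schiff-base Cr(III)Cl catalyst, (1S,2R)-aminoindanol series (10 mol %; the antipode that gives Si-face addition, to be confirmed on a model enal), 16 (3 equiv), 4 Å MS, minimal TBME, rt
Reagents that add atoms: none
Why: catalytic asymmetric hetero-Diels–Alder reaction (endo); Si-face addition to the aldehyde sets C2 as S under catalyst control, the ring forces C6 cis to C3 (4,5-cis olefin), and C6=O and C2–O are stored as a cyclic acetal carrying C15–OAc.

Step 11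
Reactants: 17
Product: 18 methyl (2Z,4R,6E)-7-[(2S)-4-(acetoxymethyl)-6-hydroxy-3,6-dihydro-2H-pyran-2-yl]-2-(bromomethyl)-6-(hydroxymethyl)-4-(3-methylbutanoyloxy)hepta-2,6-dienoate (lactol, both anomers)
Conditions: 48 % aq. HF/MeCN (1:19), 0 °C → rt
Reagents that add atoms: water, O
Why: acid hydrolysis of the allylic acetal to the lactol and fluoride cleavage of the TIPS ether in one operation; esters and the allylic bromide survive dilute aqueous HF.

Step 12
Reactants: 18
Product: 20 (3aR,4R,6E,8S,10E,11aR)-10-(acetoxymethyl)-8-hydroxy-6-(hydroxymethyl)-3-methylidene-2-oxo-2,3,3a,4,5,8,9,11a-octahydrocyclodeca[b]furan-4-yl 3-methylbutanoate, via hydroxy ester 19 (not isolated)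
Conditions: CrCl2 (8 equiv), THF/DMF (10:1), rt, 18 added over 12 h (final 2 mM); aq. NH4Cl; then PPTS (cat.), CH2Cl2, rt
Reagents that add atoms: none
Why: Proposed new method: Cr(II) inserts into the allylic C–Br bond and the allylchromium(III) adds through C7 (SE2′) to the small equilibrium amount of open (Z)-hydroxy-enal supplied by the lactol, closing the ten-membered ring at C6–C7; a chair transition state of the equilibrated allylchromium is expected to give the 6,7-anti adduct (trans lactone), attack anti to C9 with H8 in the olefin plane (A1,3 strain, acyloxy group outside) is expected to give the 7,8-relationship of the target, and the chromium alkoxide then lactonises onto the methyl ester; the closest known reaction types are the intramolecular Nozaki–Hiyama–Kishi allylation of 2-(bromomethyl)acrylates onto enals used for germacranolides and Barbier allylation of free lactols.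

Step 13
Reactants: 20
Product: 21 (3aR,4R,6E,8S,10E,11aR)-10-(acetoxymethyl)-6-formyl-8-hydroxy-3-methylidene-2-oxo-2,3,3a,4,5,8,9,11a-octahydrocyclodeca[b]furan-4-yl 3-methylbutanoate (CNP0524123.1)
Conditions: TEMPO (10 mol %), PhI(OAc)2 (1.2 equiv), CH2Cl2, rt
Reagents that add atoms: none
Why: TEMPO/PhI(OAc)2 (Piancatelli) oxidation takes the primary allylic alcohol to the enal and leaves the secondary allylic C2–OH; the olefin geometry (CHO trans to C2) is already the stable one.

## Compound list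

1 | 3,3-diethoxyprop-1-yne | CCOC(OCC)C#C | starting material
2 | (R)-trityl glycidyl ether | C1O[C@H]1COC(c2ccccc2)(c2ccccc2)c2ccccc2 | starting material
3 | (2R)-6,6-diethoxy-1-(triphenylmethoxy)hex-4-yn-2-ol | CCOC(OCC)C#CC[C@@H](O)COC(c1ccccc1)(c1ccccc1)c1ccccc1 | intermediate
4 | (3E,5R)-3-(2,2-diethoxyethylidene)-5-[(triphenylmethoxy)methyl]oxolan-2-one | CCOC(OCC)/C=C1\C[C@H](COC(c2ccccc2)(c2ccccc2)c2ccccc2)OC1=O | intermediate
5 | (2R,4E)-6,6-diethoxy-4-(hydroxymethyl)-1-(triphenylmethoxy)hex-4-en-2-ol | CCOC(OCC)/C=C(/CO)C[C@@H](O)COC(c1ccccc1)(c1ccccc1)c1ccccc1 | intermediate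
6 | (2R,4E)-6,6-diethoxy-4-{[(triisopropylsilyl)oxy]methyl}-1-(triphenylmethoxy)hex-4-en-2-ol | CCOC(OCC)/C=C(/CO[Si](C(C)C)(C(C)C)C(C)C)C[C@@H](O)COC(c1ccccc1)(c1ccccc1)c1ccccc1 | intermediate
7 | (2R,4E)-6,6-diethoxy-4-{[(triisopropylsilyl)oxy]methyl}-1-(triphenylmethoxy)hex-4-en-2-yl 3-methylbutanoate | CCOC(OCC)/C=C(/CO[Si](C(C)C)(C(C)C)C(C)C)C[C@@H](OC(=O)CC(C)C)COC(c1ccccc1)(c1ccccc1)c1ccccc1 | intermediate
8 | (2R,4E)-6,6-diethoxy-1-hydroxy-4-{[(triisopropylsilyl)oxy]methyl}hex-4-en-2-yl 3-methylbutanoate | CCOC(OCC)/C=C(/CO[Si](C(C)C)(C(C)C)C(C)C)C[C@@H](OC(=O)CC(C)C)CO | intermediate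
9 | (2R,4E)-6,6-diethoxy-1-oxo-4-{[(triisopropylsilyl)oxy]methyl}hex-4-en-2-yl 3-methylbutanoate | CCOC(OCC)/C=C(/CO[Si](C(C)C)(C(C)C)C(C)C)C[C@@H](OC(=O)CC(C)C)C=O | intermediate
10 | methyl acrylate | C=CC(=O)OC | starting material
11 | methyl (4R,6E)-8,8-diethoxy-3-hydroxy-2-methylidene-4-(3-methylbutanoyloxy)-6-{[(triisopropylsilyl)oxy]methyl}oct-6-enoate | CCOC(OCC)/C=C(/CO[Si](C(C)C)(C(C)C)C(C)C)C[C@@H](OC(=O)CC(C)C)C(O)C(=C)C(=O)OC | intermediate
12 | methyl (2Z,4R,6E)-2-(bromomethyl)-8,8-diethoxy-4-(3-methylbutanoyloxy)-6-{[(triisopropylsilyl)oxy]methyl}octa-2,6-dienoate | CCOC(OCC)/C=C(/CO[Si](C(C)C)(C(C)C)C(C)C)C[C@@H](OC(=O)CC(C)C)/C=C(\CBr)C(=O)OC | intermediate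
13 | methyl (2Z,4R,6E)-2-(bromomethyl)-4-(3-methylbutanoyloxy)-8-oxo-6-{[(triisopropylsilyl)oxy]methyl}octa-2,6-dienoate | O=C/C=C(/CO[Si](C(C)C)(C(C)C)C(C)C)C[C@@H](OC(=O)CC(C)C)/C=C(\CBr)C(=O)OC | intermediate
14 | prop-2-yn-1-yl acetate | CC(=O)OCC#C | starting material
15 | ethyl vinyl ether | C=COCC | starting material
16 | (3E)-4-ethoxy-2-methylidenebut-3-en-1-yl acetate | CCO/C=C/C(=C)COC(C)=O | intermediate
17 | methyl (2Z,4R,6E)-7-[(2S,6R)-4-(acetoxymethyl)-6-ethoxy-3,6-dihydro-2H-pyran-2-yl]-2-(bromomethyl)-4-(3-methylbutanoyloxy)-6-{[(triisopropylsilyl)oxy]methyl}hepta-2,6-dienoate | CCO[C@H]1C=C(COC(C)=O)C[C@H](O1)/C=C(/CO[Si](C(C)C)(C(C)C)C(C)C)C[C@@H](OC(=O)CC(C)C)/C=C(\CBr)C(=O)OC | intermediate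
18 | methyl (2Z,4R,6E)-7-[(2S)-4-(acetoxymethyl)-6-hydroxy-3,6-dihydro-2H-pyran-2-yl]-2-(bromomethyl)-6-(hydroxymethyl)-4-(3-methylbutanoyloxy)hepta-2,6-dienoate | OC1C=C(COC(C)=O)C[C@H](O1)/C=C(/CO)C[C@@H](OC(=O)CC(C)C)/C=C(\CBr)C(=O)OC | intermediate
19 | methyl 2-[(1S,2R,3E,6S,7E,10R)-4-(acetoxymethyl)-2,6-dihydroxy-8-(hydroxymethyl)-10-(3-methylbutanoyloxy)cyclodeca-3,7-dien-1-yl]prop-2-enoate | C=C(C(=O)OC)[C@H]1[C@H](O)/C=C(/COC(C)=O)C[C@H](O)/C=C(/CO)C[C@H]1OC(=O)CC(C)C | intermediate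
20 | (3aR,4R,6E,8S,10E,11aR)-10-(acetoxymethyl)-8-hydroxy-6-(hydroxymethyl)-3-methylidene-2-oxo-2,3,3a,4,5,8,9,11a-octahydrocyclodeca[b]furan-4-yl 3-methylbutanoate | C=C1C(=O)O[C@@H]2/C=C(/COC(C)=O)C[C@H](O)/C=C(/CO)C[C@@H](OC(=O)CC(C)C)[C@@H]12 | intermediate
21 | (3aR,4R,6E,8S,10E,11aR)-10-(acetoxymethyl)-6-formyl-8-hydroxy-3-methylidene-2-oxo-2,3,3a,4,5,8,9,11a-octahydrocyclodeca[b]furan-4-yl 3-methylbutanoate | C=C1C(=O)O[C@@H]2/C=C(/COC(C)=O)C[C@H](O)/C=C(/C=O)C[C@@H](OC(=O)CC(C)C)[C@@H]12 | target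

## Step count and risks

Total steps: 13. Longest linear sequence: 12 (steps 1–8 and 10–13); step 9 is a one-step side branch.

**Step 12 (macrocyclisation/lactonisation).** Risks are a low concentration of open enal, oligomers, and the cis-lactone or the C7 epimer. The fallback sets out from 9 and comes back at 20. It keeps the C6–C7 closure but changes the nucleophile to an allylsilane (fluoride-triggered Hosomi–Sakurai-type addition, open transition state, different stereochemical bias). Aldehyde 9 is olefinated (NaH, THF, −78 → 0 °C) with methyl 2-(dimethoxyphosphoryl)-3-(trimethylsilyl)propanoate to the allylsilane acetal F1. Aqueous oxalic acid gives the allylsilane enal F2. The hetero-Diels–Alder reaction of step 10 with 16 gives the allylsilane dihydropyran F3. PPTS in wet acetone gives the allylsilane lactol F4 with the TIPS group kept. TBAF in THF at high dilution then closes C6–C7, removes the TIPS group and, after lactonisation, gives 20.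

**Step 10 (hetero-Diels–Alder on a β,β-disubstituted enal).** Risks are low reactivity of the enal and modest facial control. The fallback sets out from 13 and comes back at 17. Keck allylation of 13 with tributyl[2-(acetoxymethyl)prop-2-en-1-yl]stannane under (S)-BINOL/Ti(OiPr)4 gives the homoallylic alcohol F5 with C2 set by the catalyst. Acetal exchange with acrolein diethyl acetal (PPTS) gives the mixed acetal F6. Ring-closing metathesis (Grubbs II) between the acrolein vinyl group and the 1,1-disubstituted olefin closes the dihydropyran and gives 17.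

**Step 2 (cyclocarbonylation of an internal alkyne bearing an acetal and a trityl ether).** Risks are poor conversion and loss of the acid-sensitive groups. The fallback sets out from 2 and comes back at 6, bypassing steps 1–3. But-2-yne-1,4-diol is monosilylated (NaH, TIPSCl) to the alkynol F7. Red-Al followed by iodine gives the (Z)-iodo alcohol F8; hydroxyl-directed anti-hydroalumination puts iodine on the future C10, cis to C2. MnO2 gives the iodo enal F9, and HC(OEt)3/PPTS gives the iodo acetal F10. Lithium–iodine exchange (t-BuLi, Et2O, −78 °C) and BF3·OEt2-mediated opening of epoxide 2, with retention of olefin geometry, give 6, which is acylated as in step 4 to 7.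

## Further compounds

F1 | step 12 | methyl (4R,6E)-8,8-diethoxy-4-(3-methylbutanoyloxy)-6-{[(triisopropylsilyl)oxy]methyl}-2-[(trimethylsilyl)methyl]octa-2,6-dienoate (2E/2Z mixture) | CCOC(OCC)/C=C(/CO[Si](C(C)C)(C(C)C)C(C)C)C[C@@H](OC(=O)CC(C)C)C=C(C[Si](C)(C)C)C(=O)OC
F2 | step 12 | methyl (4R,6E)-4-(3-methylbutanoyloxy)-8-oxo-6-{[(triisopropylsilyl)oxy]methyl}-2-[(trimethylsilyl)methyl]octa-2,6-dienoate | O=C/C=C(/CO[Si](C(C)C)(C(C)C)C(C)C)C[C@@H](OC(=O)CC(C)C)C=C(C[Si](C)(C)C)C(=O)OC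
F3 | step 12 | methyl (4R,6E)-7-[(2S,6R)-4-(acetoxymethyl)-6-ethoxy-3,6-dihydro-2H-pyran-2-yl]-4-(3-methylbutanoyloxy)-6-{[(triisopropylsilyl)oxy]methyl}-2-[(trimethylsilyl)methyl]hepta-2,6-dienoate | CCO[C@H]1C=C(COC(C)=O)C[C@H](O1)/C=C(/CO[Si](C(C)C)(C(C)C)C(C)C)C[C@@H](OC(=O)CC(C)C)C=C(C[Si](C)(C)C)C(=O)OC
F4 | step 12 | methyl (4R,6E)-7-[(2S)-4-(acetoxymethyl)-6-hydroxy-3,6-dihydro-2H-pyran-2-yl]-4-(3-methylbutanoyloxy)-6-{[(triisopropylsilyl)oxy]methyl}-2-[(trimethylsilyl)methyl]hepta-2,6-dienoate | OC1C=C(COC(C)=O)C[C@H](O1)/C=C(/CO[Si](C(C)C)(C(C)C)C(C)C)C[C@@H](OC(=O)CC(C)C)C=C(C[Si](C)(C)C)C(=O)OC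
F5 | step 10 | methyl (2Z,4R,6E,8S)-10-(acetoxymethyl)-2-(bromomethyl)-8-hydroxy-4-(3-methylbutanoyloxy)-6-{[(triisopropylsilyl)oxy]methyl}undeca-2,6,10-trienoate | C=C(COC(C)=O)C[C@H](O)/C=C(/CO[Si](C(C)C)(C(C)C)C(C)C)C[C@@H](OC(=O)CC(C)C)/C=C(\CBr)C(=O)OC
F6 | step 10 | methyl (2Z,4R,6E,8S)-10-(acetoxymethyl)-2-(bromomethyl)-8-[(1-ethoxyprop-2-en-1-yl)oxy]-4-(3-methylbutanoyloxy)-6-{[(triisopropylsilyl)oxy]methyl}undeca-2,6,10-trienoate | C=C(COC(C)=O)C[C@H](OC(OCC)C=C)/C=C(/CO[Si](C(C)C)(C(C)C)C(C)C)C[C@@H](OC(=O)CC(C)C)/C=C(\CBr)C(=O)OC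
F7 | step 2 | 4-[(triisopropylsilyl)oxy]but-2-yn-1-ol | OCC#CCO[Si](C(C)C)(C(C)C)C(C)C
F8 | step 2 | (2Z)-3-iodo-4-[(triisopropylsilyl)oxy]but-2-en-1-ol | OC/C=C(\I)CO[Si](C(C)C)(C(C)C)C(C)C
F9 | step 2 | (2Z)-3-iodo-4-[(triisopropylsilyl)oxy]but-2-enal | O=C/C=C(\I)CO[Si](C(C)C)(C(C)C)C(C)C
F10 | step 2 | {[(2Z)-4,4-diethoxy-2-iodobut-2-en-1-yl]oxy}triisopropylsilane | CCOC(OCC)/C=C(\I)CO[Si](C(C)C)(C(C)C)C(C)C
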